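The electrophile in the west run races two clocks, so I reckon with the fraction left, not the fraction made.

all flasks: electrophile 0.10 M
- west: free base 1.5 equiv; protonated nucleophile 1 equiv; run made earlier
- blue: free base 1.50 equiv; protonated nucleophile 1.50 equiv; time 2.5 h
- grey: free base 2.00 equiv; protonated nucleophile 1.50 equiv; time 2.5 h

west run (percent of the electrophile charged)

| time / min | electrophile / % | target / % |
|---|---|---|
| 8.00 | 96 | 5 |
| 12.0 | 92 | 7 |
| 15.0 | 90 | 8 |
| 25.0 | 85 | 8 |
| 40.0 | 83 | 9 |
| 60.0 | 79 | 3 |
| 90.0 | 78 | 2 |

(readings scatter by 2 percentage points)

- no earlier run changes the charge of free base; that part of a forecast is a guess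

- part of the electrophile that has reacted at the end, blue
- part of the electrophile that has reacted at the end, grey
- what raising the equivalents of free base from its lowest to its highest value here does to the part of the electrophile that has reacted (changes below 5 percentage points count as none) (no change / it falls / it rises)

The first clock is the reaction time t_r, the pseudo-first-order time of the opening fall, read at 15.0 min with its scatter:

t_r = 142 min

The reach X is the logarithm of electrophile charged over electrophile left at the stall. The second clock, the stall time τ, follows from it:

X = τ/t_r = 0.248, so τ = 35.4 min

The last west reading is 78% of electrophile, and I read that as a stall because τ is shorter than t_r. Blue has the free base of the west run. I assume that the opening pace grows with the charge of protonated nucleophile while τ holds: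

X(blue) = 0.373, so left 68.9% and reacted 31.1%

Blue's time is 4.24 τ, so I expect its stall inside the run. No run varies free base, so I keep blue's figure for grey, as a guess.

The forecast gives 31% for blue, 37% for grey and "it rises", holding that “Something needed for reaction, probably the active nucleophile, is being lost”. For grey, my figure is lower than the forecast's.

The flask gives 29.8% for blue and 31.3% for grey, a change of 1.6 percentage points, which counts as no change.

    electrophile + nucleophile → acid set free + target (k = 0.207 M⁻¹ min⁻¹)
    nucleophile + acid set free ⇌ protonated nucleophile, settled at all times (K = 55000 M⁻¹)
    acid set free + free base ⇌ salt of the base, settled at all times (K = 14000 M⁻¹)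
    2 free base → homo dimer (k = 0.341 M⁻¹ min⁻¹)
    target ⇌ isomer of the product (K = 6.90, k = 0.0856 min⁻¹)

Blue's end state gives a reach of 0.354, against my 0.373. The neighbouring flask is blue with 2.50 equiv of protonated nucleophile. The same scaling gives it a reach of 0.621, so 46.3% reacted. That neighbouring flask keeps 63% of its electrophile, a reach of 0.462, and 37.0% has reacted.

The earlier runs and the new flask are calculated with made-up constants; noise was put on by code.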